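The cyclohexene (C1 acyl carbon, C2 carrying the 3,4-dimethoxyphenyl ring, C3=C4, C5H2, C6 carrying the 4-hydroxy-3-methoxyphenyl ring) is opened at C1–C6. C6 is the benzylic carbon para to the only free phenolic OH. Anodic two-electron oxidation of that guaiacol ring turns C6 into the electrophilic carbon of a para-quinone methide, and a tethered malonate carbon (the later C1) adds to it. One operation therefore forms C1–C6, closes the ring and sets the C6 centre with its aryl group cis to that at C2. The substrate is an acyclic (R)-1-aryl-(Z)-pent-2-enyl malonate ending in the unprotected 4-alkylguaiacol. Afterwards the malonate is cut down to one carbonyl and extended to the feruloyl enol-diketone.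

Key step: step 7

Remark on numbering: all names use lowest locants for the ring alkene, so the 3,4-dimethoxyphenyl group is at C2 (allylic) and the guaiacyl group at C6 (next to the CH2); with this numbering the target is (1R,2R,6S).
Assumption: the (Sa,S,S)-phosphoramidite is taken to give the (R)-branched malonate in step 2; if the sense of induction is the opposite, the mirror-image ligand is used and nothing else changes.
Remark on tautomers: the β-diketones of steps 10 and 11 are each written as one tautomer.

Step 1
Reactants: 1 (E)-3-(3,4-dimethoxyphenyl)prop-2-en-1-ol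
Product: 2 (E)-3-(3,4-dimethoxyphenyl)prop-2-en-1-yl methyl carbonate
Conditions: ClCO2Me, pyridine, CH2Cl2, 0 °C
Reagents that add atoms: methyl chloroformate, COC(=O)Cl
Why: O-acylation of the primary allylic alcohol with a chloroformate installs the carbonate leaving group for iridium allyl chemistry and leaves the E-alkene untouched.

Step 2
Reactants: 2 (E)-3-(3,4-dimethoxyphenyl)prop-2-en-1-yl methyl carbonate; 3 dimethyl malonate
Product: 4 dimethyl 2-[(1R)-1-(3,4-dimethoxyphenyl)prop-2-en-1-yl]propanedioate
Conditions: [Ir(cod)Cl]2 (2 mol %), (Sa,S,S)-binaphthol bis(1-phenylethyl)amine phosphoramidite (4 mol %), TBD (8 mol %), THF, rt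
Reagents that add atoms: none
Why: Iridium-catalysed asymmetric allylic alkylation under salt-free conditions: the malonate, deprotonated by the methoxide released from the carbonate, attacks the aryl-substituted terminus of the iridium allyl complex, and the ligand configuration sets the (R) centre (the later C2).

Step 3
Reactants: 5 4-bromo-2-methoxyphenol
Product: 6 (4-bromo-2-methoxyphenoxy)(tert-butyl)dimethylsilane
Conditions: TBSCl, imidazole, DMF, rt
Reagents that add atoms: tert-butyldimethylsilyl chloride, CC(C)(C)[Si](C)(C)Cl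
Why: Imidazole-promoted silylation masks the acidic phenol for the organozinc coupling and the metathesis that follow.

Step 4
Reactants: 6 (4-bromo-2-methoxyphenoxy)(tert-butyl)dimethylsilane
Product: 7 tert-butyl[4-(but-3-en-1-yl)-2-methoxyphenoxy]dimethylsilane
Conditions: but-3-enylzinc bromide, Pd(OAc)2 (2 mol %), SPhos (4 mol %), THF, 40 °C
Reagents that add atoms: but-3-enylzinc bromide, C=CCC[Zn]Br
Why: Negishi sp2–sp3 cross-coupling, in which the bulky biaryl phosphine favours reductive elimination over β-hydride elimination so that the terminal alkene should stay in place.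

Step 5
Reactants: 4 dimethyl 2-[(1R)-1-(3,4-dimethoxyphenyl)prop-2-en-1-yl]propanedioate; 7 tert-butyl[4-(but-3-en-1-yl)-2-methoxyphenoxy]dimethylsilane (3 equiv)
Product: 8 dimethyl 2-[(1R,2Z)-5-{4-[(tert-butyldimethylsilyl)oxy]-3-methoxyphenyl}-1-(3,4-dimethoxyphenyl)pent-2-en-1-yl]propanedioate
Conditions: Z-selective cyclometalated Ru–NHC nitrato metathesis catalyst (5 mol %), THF, 35 °C, static vacuum
Reagents that add atoms: none
Why: Z-selective olefin cross-metathesis of an allylic-branched terminal alkene with an unhindered terminal alkene, in which the chelated catalyst forces a side-bound all-syn metallacycle that releases the cis-alkene, ethene loss drives the reaction and the stereocentre is not involved.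

Step 6
Reactants: 8 dimethyl 2-[(1R,2Z)-5-{4-[(tert-butyldimethylsilyl)oxy]-3-methoxyphenyl}-1-(3,4-dimethoxyphenyl)pent-2-en-1-yl]propanedioate
Product: 9 dimethyl 2-[(1R,2Z)-1-(3,4-dimethoxyphenyl)-5-(4-hydroxy-3-methoxyphenyl)pent-2-en-1-yl]propanedioate
Conditions: TBAF, AcOH, THF, 0 °C
Reagents that add atoms: none
Why: Fluoride cleavage of the aryl silyl ether, buffered with acetic acid so that neither the malonate nor the Z-alkene is exposed to base.

Step 7
Reactants: 9 dimethyl 2-[(1R,2Z)-1-(3,4-dimethoxyphenyl)-5-(4-hydroxy-3-methoxyphenyl)pent-2-en-1-yl]propanedioate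
Product: 11 dimethyl (2S,6R)-2-(3,4-dimethoxyphenyl)-6-(4-hydroxy-3-methoxyphenyl)cyclohex-3-ene-1,1-dicarboxylate, via para-quinone methide 10 (not isolated)
Conditions: undivided cell, graphite anode, Pt cathode, constant current (about 1 mA cm⁻², stopped near 2 F mol⁻¹), Mg(ClO4)2 (0.1 M), 2,6-lutidine (3 equiv), MeCN/CH2Cl2, 5 mM, 0 °C
Reagents that add atoms: none
Why: Proposed new method: at the carbon anode the guaiacol OH of 9 (the only free phenol, whose lutidine-assisted oxidation lies well below the onset of the 1,2-dimethoxyarene, the alkene and the un-ionised malonate) should lose two electrons and the phenolic proton to give a phenoxonium ion, which sheds its para-benzylic proton to form quinone methide 10; the Mg2+-chelated malonate, enolised by lutidine, then adds through C1 to the exocyclic methide carbon (C6) and the aromatic ring is restored. The closest known reactions are anodic side-chain functionalisation of 4-alkylphenols through quinone methides and base- or Lewis-acid-promoted 1,6-addition of malonates to para-quinone methides; their intramolecular combination is not established. The ring closes 6-exo-trig (C1 onto C6), which is possible only because the Z-alkene places both chain ends on the same side. The new centre C6 is controlled by C2: in a chair-like transition state the C2 aryl group sits pseudo-equatorial and the quinone methide ring equatorial, which should give the cis-2,6 (2S,6R) isomer, and any reversibility of the addition leads to the same diequatorial product. The step needs ring closure to outrun tautomerisation of 10 to the dienylphenol, phenoxyl dimerisation and further oxidation of the product phenol; high dilution, low temperature, a weak non-nucleophilic base, pre-organisation by Mg2+ chelation and the charge limit are meant to secure this.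

Step 8
Reactants: 11 dimethyl (2S,6R)-2-(3,4-dimethoxyphenyl)-6-(4-hydroxy-3-methoxyphenyl)cyclohex-3-ene-1,1-dicarboxylate
Product: 13 methyl (1R,2R,6S)-2-(3,4-dimethoxyphenyl)-6-(4-hydroxy-3-methoxyphenyl)cyclohex-3-ene-1-carboxylate, via C1-epimeric monoester mixture 12 (not isolated)
Conditions: LiCl, DMSO, H2O, 150 °C; then NaOMe, MeOH, 50 °C
Reagents that add atoms: none
Why: Krapcho dealkoxycarbonylation (chloride attacks one ester methyl, the carboxylate loses CO2 and the ester enolate is protonated) followed by methoxide equilibration of the only enolisable centre, which should place the C1 ester equatorial and trans to both aryl groups (1R); any remaining epimer can be separated and re-equilibrated.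

Step 9
Reactants: 13 methyl (1R,2R,6S)-2-(3,4-dimethoxyphenyl)-6-(4-hydroxy-3-methoxyphenyl)cyclohex-3-ene-1-carboxylate
Product: 15 1-[(1R,2R,6S)-2-(3,4-dimethoxyphenyl)-6-(4-hydroxy-3-methoxyphenyl)cyclohex-3-en-1-yl]ethan-1-one, via N-methoxy-N-methylamide 14 (not isolated)
Conditions: MeNH(OMe)·HCl, i-PrMgCl, THF, −20 °C to rt; then MeMgBr, 0 °C; aq. HCl
Reagents that add atoms: methylmagnesium bromide, C[Mg]Br; N,O-dimethylhydroxylamine hydrochloride, CNOC.Cl (its atoms stay only in 14)
Why: Weinreb ketone synthesis in one pot: the magnesium amide converts the ester into the N-methoxy-N-methylamide, whose stable magnesium chelate takes up a single methyl group and gives the methyl ketone on work-up, with the phenol carried as its magnesium phenoxide and C1 already at its thermodynamic configuration.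

Step 10
Reactants: 15 1-[(1R,2R,6S)-2-(3,4-dimethoxyphenyl)-6-(4-hydroxy-3-methoxyphenyl)cyclohex-3-en-1-yl]ethan-1-one
Product: 16 1-[(1R,2R,6S)-2-(3,4-dimethoxyphenyl)-6-(4-hydroxy-3-methoxyphenyl)cyclohex-3-en-1-yl]butane-1,3-dione
Conditions: NaH, EtOAc, THF, 60 °C; then aq. HCl
Reagents that add atoms: ethyl acetate, CCOC(C)=O
Why: Crossed Claisen condensation in which the methyl-side enolate is acetylated by ethyl acetate and the equilibrium is pulled over by the diketonate, which only acylation at CH3 (not at the methine C1) can form.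

Step 11
Reactants: 16 1-[(1R,2R,6S)-2-(3,4-dimethoxyphenyl)-6-(4-hydroxy-3-methoxyphenyl)cyclohex-3-en-1-yl]butane-1,3-dione; 17 vanillin
Product: 18 (2Z,4E)-1-[(1R,2R,6S)-2-(3,4-dimethoxyphenyl)-6-(4-hydroxy-3-methoxyphenyl)cyclohex-3-en-1-yl]-3-hydroxy-5-(4-hydroxy-3-methoxyphenyl)penta-2,4-dien-1-one
Conditions: B2O3, B(On-Bu)3, n-BuNH2 (cat.), EtOAc, 75 °C; then dilute HCl, 50 °C
Reagents that add atoms: none
Why: Boron-templated aldol condensation as used for curcuminoids: the boron chelate blocks the central CH2, so the amine-catalysed condensation with the aldehyde occurs at the terminal methyl and dehydration gives the E-styryl enol-diketone, which dilute acid sets free; free phenols are tolerated and no stereocentre is touched.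

Compound list
1 | (E)-3-(3,4-dimethoxyphenyl)prop-2-en-1-ol | OC/C=C/c1ccc(OC)c(OC)c1 | starting material
2 | (E)-3-(3,4-dimethoxyphenyl)prop-2-en-1-yl methyl carbonate | COC(=O)OC/C=C/c1ccc(OC)c(OC)c1 | intermediate
3 | dimethyl malonate | COC(=O)CC(=O)OC | starting material
4 | dimethyl 2-[(1R)-1-(3,4-dimethoxyphenyl)prop-2-en-1-yl]propanedioate | COC(=O)C(C(=O)OC)[C@H](c1ccc(OC)c(OC)c1)C=C | intermediate
5 | 4-bromo-2-methoxyphenol | COc1cc(Br)ccc1O | starting material
6 | (4-bromo-2-methoxyphenoxy)(tert-butyl)dimethylsilane | COc1cc(Br)ccc1O[Si](C)(C)C(C)(C)C | intermediate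
7 | tert-butyl[4-(but-3-en-1-yl)-2-methoxyphenoxy]dimethylsilane | COc1cc(CCC=C)ccc1O[Si](C)(C)C(C)(C)C | intermediate
8 | dimethyl 2-[(1R,2Z)-5-{4-[(tert-butyldimethylsilyl)oxy]-3-methoxyphenyl}-1-(3,4-dimethoxyphenyl)pent-2-en-1-yl]propanedioate | COC(=O)C(C(=O)OC)[C@H](c1ccc(OC)c(OC)c1)/C=C\CCc1ccc(O[Si](C)(C)C(C)(C)C)c(OC)c1 | intermediate
9 | dimethyl 2-[(1R,2Z)-1-(3,4-dimethoxyphenyl)-5-(4-hydroxy-3-methoxyphenyl)pent-2-en-1-yl]propanedioate | COC(=O)C(C(=O)OC)[C@H](c1ccc(OC)c(OC)c1)/C=C\CCc1ccc(O)c(OC)c1 | intermediate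
10 | para-quinone methide: dimethyl 2-[(1R,2Z)-1-(3,4-dimethoxyphenyl)-5-(3-methoxy-4-oxocyclohexa-2,5-dien-1-ylidene)pent-2-en-1-yl]propanedioate | COC(=O)C(C(=O)OC)[C@H](c1ccc(OC)c(OC)c1)/C=C\CC=C1C=CC(=O)C(OC)=C1 | intermediate (not isolated)
11 | dimethyl (2S,6R)-2-(3,4-dimethoxyphenyl)-6-(4-hydroxy-3-methoxyphenyl)cyclohex-3-ene-1,1-dicarboxylate | COC(=O)C1(C(=O)OC)[C@@H](c2ccc(O)c(OC)c2)CC=C[C@H]1c1ccc(OC)c(OC)c1 | intermediate
12 | methyl (2R,6S)-2-(3,4-dimethoxyphenyl)-6-(4-hydroxy-3-methoxyphenyl)cyclohex-3-ene-1-carboxylate, mixture of C1 epimers | COC(=O)C1[C@@H](c2ccc(O)c(OC)c2)CC=C[C@H]1c1ccc(OC)c(OC)c1 | intermediate (not isolated)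
13 | methyl (1R,2R,6S)-2-(3,4-dimethoxyphenyl)-6-(4-hydroxy-3-methoxyphenyl)cyclohex-3-ene-1-carboxylate | COC(=O)[C@@H]1[C@@H](c2ccc(O)c(OC)c2)CC=C[C@H]1c1ccc(OC)c(OC)c1 | intermediate
14 | (1R,2R,6S)-2-(3,4-dimethoxyphenyl)-6-(4-hydroxy-3-methoxyphenyl)-N-methoxy-N-methylcyclohex-3-ene-1-carboxamide | CON(C)C(=O)[C@@H]1[C@@H](c2ccc(O)c(OC)c2)CC=C[C@H]1c1ccc(OC)c(OC)c1 | intermediate (not isolated)
15 | 1-[(1R,2R,6S)-2-(3,4-dimethoxyphenyl)-6-(4-hydroxy-3-methoxyphenyl)cyclohex-3-en-1-yl]ethan-1-one | CC(=O)[C@@H]1[C@@H](c2ccc(O)c(OC)c2)CC=C[C@H]1c1ccc(OC)c(OC)c1 | intermediate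
16 | 1-[(1R,2R,6S)-2-(3,4-dimethoxyphenyl)-6-(4-hydroxy-3-methoxyphenyl)cyclohex-3-en-1-yl]butane-1,3-dione | CC(=O)CC(=O)[C@@H]1[C@@H](c2ccc(O)c(OC)c2)CC=C[C@H]1c1ccc(OC)c(OC)c1 | intermediate
17 | vanillin (4-hydroxy-3-methoxybenzaldehyde) | COc1cc(C=O)ccc1O | starting material
18 | (2Z,4E)-1-[(1R,2R,6S)-2-(3,4-dimethoxyphenyl)-6-(4-hydroxy-3-methoxyphenyl)cyclohex-3-en-1-yl]-3-hydroxy-5-(4-hydroxy-3-methoxyphenyl)penta-2,4-dien-1-one | COc1cc(/C=C/C(O)=C/C(=O)[C@@H]2[C@@H](c3ccc(O)c(OC)c3)CC=C[C@H]2c2ccc(OC)c(OC)c2)ccc1O | target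

Total step count: 11. Longest linear sequence: 9 steps (steps 1, 2, 5, 6, 7, 8, 9, 10, 11; the branch through steps 3 and 4 is equally long).

Steps most likely to fail

Step 7. The quinone methide may tautomerise to the conjugated dienylphenol, the phenoxyl radical may dimerise, or the product phenol may be oxidised further before or after C1 attacks. The fallback makes the same quinone methide without any oxidation, by fluoride-triggered 1,6-elimination, which is known chemistry. It sets out from 4. Vanillin 17 is silylated (TBSCl, imidazole) to 4-[(tert-butyldimethylsilyl)oxy]-3-methoxybenzaldehyde F1, allylated with allylmagnesium bromide to racemic 1-{4-[(tert-butyldimethylsilyl)oxy]-3-methoxyphenyl}but-3-en-1-ol F2 and acetylated (Ac2O, pyridine, DMAP) to 1-{4-[(tert-butyldimethylsilyl)oxy]-3-methoxyphenyl}but-3-en-1-yl acetate F3. Z-selective cross-metathesis of 4 with F3 under the conditions of step 5 should give dimethyl 2-[(1R,2Z)-5-acetoxy-5-{4-[(tert-butyldimethylsilyl)oxy]-3-methoxyphenyl}-1-(3,4-dimethoxyphenyl)pent-2-en-1-yl]propanedioate F4, in which either configuration at the acetate carbon serves. TBAF in THF at −40 °C removes the silyl group, the phenoxide expels acetate to give quinone methide 10 while fluoride holds the malonate as its enolate, and the 1,6-addition brings the route back at 11.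

Step 5. The bulky allylic-branched alkene may fail to enter the catalytic cycle, the Z-selectivity may erode through secondary metathesis, or the double bond may migrate towards the arene. The fallback replaces metathesis by olefination and sets out from 4. Ozonolysis (O3, CH2Cl2/MeOH, −78 °C; Me2S) should give dimethyl 2-[(1R)-1-(3,4-dimethoxyphenyl)-2-oxoethyl]propanedioate F5. Commercial 3-(4-hydroxy-3-methoxyphenyl)propan-1-ol is converted by Appel bromination into 4-(3-bromopropyl)-2-methoxyphenol F6 and by heating with PPh3 into [3-(4-hydroxy-3-methoxyphenyl)propyl]triphenylphosphonium bromide F7. The unstabilised ylide of F7 (NaHMDS, THF, −78 °C, with extra equivalents for the phenol and for the malonate, which as its enolate also shields the neighbouring α-aryl aldehyde centre from enolisation) should give the Z-alkene in a salt-free Wittig reaction. The route comes back at 9, and steps 3, 4 and 6 are then not needed.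

Step 9. The C1 ester, flanked by two aryl-bearing carbons, may be enolised by the magnesium amide instead of attacked, so that 13 is returned. The fallback uses carbonyl methylenation in place of acyl substitution and sets out from 13. The titanium–aluminium methylidene reagent Cp2Ti(μ-CH2)(μ-Cl)AlMe2 (excess, to cover the phenol; THF/toluene, −40 °C to rt) should convert the ester carbonyl into the methyl enol ether 4-[(1S,5R,6R)-5-(3,4-dimethoxyphenyl)-6-(1-methoxyethenyl)cyclohex-3-en-1-yl]-2-methoxyphenol F8. Dilute HCl in THF hydrolyses it to the methyl ketone, and the route comes back at 15.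

Further compounds
F1 | step 7 | 4-[(tert-butyldimethylsilyl)oxy]-3-methoxybenzaldehyde | COc1cc(C=O)ccc1O[Si](C)(C)C(C)(C)C
F2 | step 7 | 1-{4-[(tert-butyldimethylsilyl)oxy]-3-methoxyphenyl}but-3-en-1-ol (racemic) | COc1cc(C(O)CC=C)ccc1O[Si](C)(C)C(C)(C)C
F3 | step 7 | 1-{4-[(tert-butyldimethylsilyl)oxy]-3-methoxyphenyl}but-3-en-1-yl acetate (racemic) | COc1cc(C(CC=C)OC(C)=O)ccc1O[Si](C)(C)C(C)(C)C
F4 | step 7 | dimethyl 2-[(1R,2Z)-5-acetoxy-5-{4-[(tert-butyldimethylsilyl)oxy]-3-methoxyphenyl}-1-(3,4-dimethoxyphenyl)pent-2-en-1-yl]propanedioate (both C5 epimers) | COC(=O)C(C(=O)OC)[C@H](c1ccc(OC)c(OC)c1)/C=C\CC(OC(C)=O)c1ccc(O[Si](C)(C)C(C)(C)C)c(OC)c1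
F5 | step 5 | dimethyl 2-[(1R)-1-(3,4-dimethoxyphenyl)-2-oxoethyl]propanedioate | COC(=O)C(C(=O)OC)[C@H](c1ccc(OC)c(OC)c1)C=O
F6 | step 5 | 4-(3-bromopropyl)-2-methoxyphenol | COc1cc(CCCBr)ccc1O
F7 | step 5 | [3-(4-hydroxy-3-methoxyphenyl)propyl]triphenylphosphonium bromide | COc1cc(CCC[P+](c2ccccc2)(c2ccccc2)c2ccccc2)ccc1O.[Br-]
F8 | step 9 | 4-[(1S,5R,6R)-5-(3,4-dimethoxyphenyl)-6-(1-methoxyethenyl)cyclohex-3-en-1-yl]-2-methoxyphenol | COC(=C)[C@@H]1[C@@H](c2ccc(O)c(OC)c2)CC=C[C@H]1c1ccc(OC)c(OC)c1
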